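The ten-membered carbocycle (C1–C10) is closed last, across C9–C10, by an intramolecular Nozaki–Hiyama–Kishi reaction on a seco-aldehyde that already holds the cis-fused α-methylene-γ-lactone (O–C6–C7–C11–C12) and the C8 epoxyangelate. The step exploits the C9 carbinol allylic to the (Z)-C1=C10 alkene: the (Z)-alkenyl iodide and the cis-lactone hold both arms on one face, and ring closure sets C9 and frees its hydroxyl beside the C8 ester, giving the target directly. The precursor is an open-chain (Z)-2-iodoalkene/α-acyloxy aldehyde built from geranyl acetate, (S)-glyceraldehyde acetonide, methyl acrylate and angelic acid by a syn-selective indium allylation–lactonisation.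

Key step: step 15

Remark on the chemistry: germacrane numbering is used (C12 lactone carbonyl, C11=C13 methylidene, C6 lactone carbinol, C8 acyloxy, C9 hydroxy, C14 and C15 the methyls on C10 and C4). The target is read as (6S,7S,8R,9R), 1(10)Z,4E, with a cis-fused 12,6-lactone and a (2S,3S)-epoxyangelate. Compounds 1, 7, 8 and 15 are taken as commercial.

Step 1
Reactants: 1 geranyl acetate
Product: 3 (2E)-3-methyl-6-oxohex-2-en-1-yl acetate, via secondary ozonide 2 (not isolated)
Conditions: O3 (1 equiv), CH2Cl2, pyridine (cat.), −78 °C; Me2S, −78 °C → rt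
Reagents that add atoms: ozone [O-][O+]=O
Why: Chemoselective ozonolysis with reductive work-up should cleave only the electron-rich terminal isopropylidene alkene, because the C2=C3 alkene is deactivated by the allylic acetate, and the E geometry of the later C4=C5 bond is carried over unchanged.

Step 2
Reactants: 3 (2E)-3-methyl-6-oxohex-2-en-1-yl acetate
Product: 4 (2E,6Z)-7-iodo-3-methylocta-2,6-dien-1-yl acetate
Conditions: EtPPh3I, n-BuLi, THF, rt; I2, −78 °C; NaHMDS, −78 → −20 °C; then 3, −78 °C
Reagents that add atoms: ethyltriphenylphosphonium iodide CC[P+](c1ccccc1)(c1ccccc1)c1ccccc1.[I-]; iodine II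
Why: A Stork–Zhao-type Wittig olefination with the α-iodo ylide Ph3P=C(I)CH3 should give the (Z)-2-iodo-2-alkene under kinetic control at low temperature, which fixes the later cis C1=C10 geometry, and the acetate is not attacked at −78 °C.

Step 3
Reactants: 4 (2E,6Z)-7-iodo-3-methylocta-2,6-dien-1-yl acetate
Product: 5 (2E,6Z)-7-iodo-3-methylocta-2,6-dien-1-ol
Conditions: K2CO3 (cat.), MeOH, 0 °C → rt
Reagents that add atoms: none
Why: Base-catalysed transesterification (methanolysis) removes the acetate without touching the alkenyl iodide or either alkene geometry.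

Step 4
Reactants: 5 (2E,6Z)-7-iodo-3-methylocta-2,6-dien-1-ol
Product: 6 (2E,6Z)-7-iodo-3-methylocta-2,6-dienal
Conditions: MnO2, CH2Cl2, rt
Reagents that add atoms: none
Why: Manganese dioxide oxidation is selective for the allylic alcohol and should give the E-enal without isomerisation.

Step 5
Reactants: 7 (S)-glyceraldehyde acetonide [(4S)-2,2-dimethyl-1,3-dioxolane-4-carbaldehyde]; 8 methyl acrylate
Product: 9 methyl 2-{hydroxy[(4S)-2,2-dimethyl-1,3-dioxolan-4-yl]methyl}prop-2-enoate (mixture of carbinol epimers)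
Conditions: DABCO, 1,4-dioxane/H2O (1:1), rt
Reagents that add atoms: none
Why: The Morita–Baylis–Hillman reaction joins the acrylate α-carbon to the aldehyde under mild amine catalysis that should leave the dioxolane centre intact; the new carbinol centre may form as a mixture because it is removed in step 6.

Step 6
Reactants: 9 methyl 2-{hydroxy[(4S)-2,2-dimethyl-1,3-dioxolan-4-yl]methyl}prop-2-enoate
Product: 10 methyl (2Z)-2-(bromomethyl)-3-[(4R)-2,2-dimethyl-1,3-dioxolan-4-yl]prop-2-enoate
Conditions: NBS, Me2S, CH2Cl2, 0 °C → rt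
Reagents that add atoms: N-bromosuccinimide O=C1CCC(=O)N1Br
Why: Corey–Kim-type activation of the alcohol followed by SN2′ attack of bromide should convert both carbinol epimers into the single, thermodynamically favoured (Z)-2-(bromomethyl)enoate, with the acid-sensitive acetonide untouched.

Step 7
Reactants: 6 (2E,6Z)-7-iodo-3-methylocta-2,6-dienal; 10 methyl (2Z)-2-(bromomethyl)-3-[(4R)-2,2-dimethyl-1,3-dioxolan-4-yl]prop-2-enoate
Product: 12 (4S,5S)-4-[(4R)-2,2-dimethyl-1,3-dioxolan-4-yl]-5-[(1E,5Z)-6-iodo-2-methylhepta-1,5-dien-1-yl]-3-methylideneoxolan-2-one, via syn hydroxy ester 11 (not isolated)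
Conditions: In powder, THF/H2O (1:1), rt; then PPTS (cat.), toluene, 60 °C
Reagents that add atoms: none
Why: The indium-mediated Barbier allylation of the (Z)-configured 2-(alkoxycarbonyl)allyl reagent should pass through a chair transition state with the enal substituent equatorial and give the syn adduct (cis-lactone after acid-catalysed lactonisation), and the aldehyde is expected to add anti to the allylic C8–O bond with C8–H eclipsing the allyl unit (A1,3 strain, the sense known for osmylation of (Z)-alkenes carrying this dioxolane), which sets C6 and C7 as S,S relative to C8.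

Step 8
Reactants: 12 lactone acetonide
Product: 13 (4R,5S)-4-[(1R)-1,2-dihydroxyethyl]-5-[(1E,5Z)-6-iodo-2-methylhepta-1,5-dien-1-yl]-3-methylideneoxolan-2-one
Conditions: AcOH/H2O/THF (3:1:1), 40 °C
Reagents that add atoms: none
Why: Mild acid hydrolysis of the terminal acetonide frees the C8/C9 diol without opening the lactone or ionising the allylic C6–O bond (the change of descriptor at the ring carbon is only a priority change).

Step 9
Reactants: 13 diol lactone
Product: 14 (4R,5S)-4-[(1R)-1-hydroxy-2-(triethylsilyloxy)ethyl]-5-[(1E,5Z)-6-iodo-2-methylhepta-1,5-dien-1-yl]-3-methylideneoxolan-2-one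
Conditions: TESCl (1.05 equiv), Et3N, DMAP (cat.), CH2Cl2, −40 °C
Reagents that add atoms: chlorotriethylsilane CC[Si](Cl)(CC)CC
Why: Silylation at low temperature should take the primary C9 hydroxyl in preference to the hindered secondary C8 hydroxyl next to the C7 branch.

Step 10
Reactants: 15 angelic acid [(2Z)-2-methylbut-2-enoic acid]
Product: 16 (2Z)-2-methylbut-2-en-1-ol
Conditions: LiAlH4, Et2O, 0 °C
Reagents that add atoms: none
Why: Hydride reduction of the acid gives the allylic alcohol with the Z geometry retained.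

Step 11
Reactants: 16 (2Z)-2-methylbut-2-en-1-ol
Product: 17 [(2R,3S)-2,3-dimethyloxiran-2-yl]methanol
Conditions: Ti(OiPr)4 (cat.), D-(−)-DIPT (cat.), t-BuOOH, 4 Å MS, CH2Cl2, −20 °C
Reagents that add atoms: tert-butyl hydroperoxide CC(C)(C)OO
Why: The Sharpless asymmetric epoxidation delivers oxygen syn to the Z-alkene on the face selected by D-(−)-tartrate (opposite to that of L-(+)-tartrate), which sets both epoxide centres as (2R,3S).

Step 12
Reactants: 17 [(2R,3S)-2,3-dimethyloxiran-2-yl]methanol
Product: 18 (2S,3S)-2,3-dimethyloxirane-2-carboxylic acid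
Conditions: RuCl3·xH2O (cat.), NaIO4, CCl4/MeCN/H2O, 0 °C → rt
Reagents that add atoms: water O
Why: Ruthenium tetroxide-catalysed oxidation takes the primary epoxy alcohol to the glycidic acid without touching the epoxide centres (the descriptor at C2 changes only through priorities).

Step 13
Reactants: 14 C8 alcohol; 18 (2S,3S)-2,3-dimethyloxirane-2-carboxylic acid
Product: 20 (1R)-1-[(2S,3S)-2-[(1E,5Z)-6-iodo-2-methylhepta-1,5-dien-1-yl]-4-methylidene-5-oxooxolan-3-yl]-2-[(triethylsilyl)oxy]ethyl (2S,3S)-2,3-dimethyloxirane-2-carboxylate, via mixed anhydride 19 (not isolated)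
Conditions: 2,4,6-Cl3C6H2COCl, Et3N, THF, rt; then 14, DMAP, toluene, rt
Reagents that add atoms: none
Why: The Yamaguchi esterification is suited to a hindered secondary alcohol and an α-quaternary acid and acylates oxygen with retention at C8, under amine conditions too mild for translactonisation.

Step 14
Reactants: 20 C8 ester, C9 TES ether
Product: 21 (1R)-1-[(2S,3S)-2-[(1E,5Z)-6-iodo-2-methylhepta-1,5-dien-1-yl]-4-methylidene-5-oxooxolan-3-yl]-2-oxoethyl (2S,3S)-2,3-dimethyloxirane-2-carboxylate
Conditions: (COCl)2, DMSO, CH2Cl2, −78 → −35 °C; i-Pr2NEt, −78 → −20 °C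
Reagents that add atoms: none
Why: Swern conditions convert a primary triethylsilyl ether directly into the aldehyde through the alkoxysulfonium ion, so no free C9 alcohol is present to accept the acyl group, and the cold hindered base should spare the C8 centre.

Step 15
Reactants: 21 seco-aldehyde
Product: 22 target, (3aS,4R,5R,6Z,10E,11aS)-5-hydroxy-6,10-dimethyl-3-methylidene-2-oxo-2,3,3a,4,5,8,9,11a-octahydrocyclodeca[b]furan-4-yl (2S,3S)-2,3-dimethyloxirane-2-carboxylate
Conditions: CrCl2 (excess), NiCl2 (cat.), degassed DMSO, rt, high dilution (slow addition of 21)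
Reagents that add atoms: none
Why: Ni(0) formed in situ inserts into the C10–I bond with retention of the Z geometry, transmetalation gives an alkenylchromium(III) species that adds to the C9 aldehyde, and work-up of the Cr(III) alkoxide frees the C9 hydroxyl; this is an intramolecular Nozaki–Hiyama–Kishi reaction, a standard way to close medium rings at an allylic carbinol. The ten-membered ring closes by C9–C10 bond formation (1,2-addition of C(sp2)–Cr to the carbonyl, exo with respect to C=O), leaving C1=C10 endocyclic and cis as set by the (Z)-iodide. The new stereocentre C9 is controlled by C8 through the conformation of the closing ring: with the C8–O bond anti to the incoming C10 (polar Felkin–Anh arrangement), the tether from C7 is expected to reach C9 only when the aldehyde C–H rather than C=O eclipses C7–C8, which puts the oxygen on the periphery and gives the 8,9-trans (9R) alcohol. The step needs ring closure over oligomerisation, which high dilution, the cis-lactone (C5 and C8 arms on one face) and the cis alkenyl iodide should secure. It also needs chemoselectivity: alkenylchromium reagents add to aldehydes but not to the lactone, the ester, the epoxide or the C11=C13 acrylate unit, and a Cr(III) alkoxide is a poor trigger for acyl migration from O8.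

Compound list
1 | geranyl acetate, (2E)-3,7-dimethylocta-2,6-dien-1-yl acetate | CC(C)=CCC/C(C)=C/COC(C)=O | starting material
2 | secondary ozonide, (2E)-5-(5,5-dimethyl-1,2,4-trioxolan-3-yl)-3-methylpent-2-en-1-yl acetate | CC1(C)OOC(CC/C(C)=C/COC(C)=O)O1 | intermediate
3 | (2E)-3-methyl-6-oxohex-2-en-1-yl acetate | O=CCC/C(C)=C/COC(C)=O | intermediate
4 | (2E,6Z)-7-iodo-3-methylocta-2,6-dien-1-yl acetate | C/C(I)=C/CC/C(C)=C/COC(C)=O | intermediate
5 | (2E,6Z)-7-iodo-3-methylocta-2,6-dien-1-ol | C/C(I)=C/CC/C(C)=C/CO | intermediate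
6 | (2E,6Z)-7-iodo-3-methylocta-2,6-dienal | C/C(I)=C/CC/C(C)=C/C=O | intermediate
7 | (S)-glyceraldehyde acetonide, (4S)-2,2-dimethyl-1,3-dioxolane-4-carbaldehyde | O=C[C@@H]1COC(C)(C)O1 | starting material
8 | methyl acrylate | C=CC(=O)OC | starting material
9 | methyl 2-{hydroxy[(4S)-2,2-dimethyl-1,3-dioxolan-4-yl]methyl}prop-2-enoate (carbinol epimers) | C=C(C(=O)OC)C(O)[C@@H]1COC(C)(C)O1 | intermediate
10 | methyl (2Z)-2-(bromomethyl)-3-[(4R)-2,2-dimethyl-1,3-dioxolan-4-yl]prop-2-enoate | COC(=O)/C(CBr)=C/[C@@H]1COC(C)(C)O1 | intermediate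
11 | syn hydroxy ester, methyl (3S,4S,5E,9Z)-3-[(4R)-2,2-dimethyl-1,3-dioxolan-4-yl]-4-hydroxy-10-iodo-6-methyl-2-methylideneundeca-5,9-dienoate | C=C(C(=O)OC)[C@@H]([C@@H](O)/C=C(\C)CC/C=C(/C)I)[C@@H]1COC(C)(C)O1 | intermediate
12 | (4S,5S)-4-[(4R)-2,2-dimethyl-1,3-dioxolan-4-yl]-5-[(1E,5Z)-6-iodo-2-methylhepta-1,5-dien-1-yl]-3-methylideneoxolan-2-one (cis-lactone) | C=C1C(=O)O[C@@H](/C=C(\C)CC/C=C(/C)I)[C@H]1[C@@H]2COC(C)(C)O2 | intermediate
13 | (4R,5S)-4-[(1R)-1,2-dihydroxyethyl]-5-[(1E,5Z)-6-iodo-2-methylhepta-1,5-dien-1-yl]-3-methylideneoxolan-2-one | C=C1C(=O)O[C@@H](/C=C(\C)CC/C=C(/C)I)[C@H]1[C@@H](O)CO | intermediate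
14 | (4R,5S)-4-[(1R)-1-hydroxy-2-(triethylsilyloxy)ethyl]-5-[(1E,5Z)-6-iodo-2-methylhepta-1,5-dien-1-yl]-3-methylideneoxolan-2-one | C=C1C(=O)O[C@@H](/C=C(\C)CC/C=C(/C)I)[C@H]1[C@@H](O)CO[Si](CC)(CC)CC | intermediate
15 | angelic acid, (2Z)-2-methylbut-2-enoic acid | C/C=C(/C)C(=O)O | starting material
16 | (2Z)-2-methylbut-2-en-1-ol | C/C=C(/C)CO | intermediate
17 | [(2R,3S)-2,3-dimethyloxiran-2-yl]methanol | OC[C@@]1(C)O[C@H]1C | intermediate
18 | (2S,3S)-2,3-dimethyloxirane-2-carboxylic acid | OC(=O)[C@@]1(C)O[C@H]1C | intermediate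
19 | mixed anhydride, (2S,3S)-2,3-dimethyloxirane-2-carboxylic 2,4,6-trichlorobenzoic anhydride | O=C(OC(=O)[C@@]1(C)O[C@H]1C)c1c(Cl)cc(Cl)cc1Cl | intermediate
20 | (1R)-1-[(2S,3S)-2-[(1E,5Z)-6-iodo-2-methylhepta-1,5-dien-1-yl]-4-methylidene-5-oxooxolan-3-yl]-2-[(triethylsilyl)oxy]ethyl (2S,3S)-2,3-dimethyloxirane-2-carboxylate | C=C1C(=O)O[C@@H](/C=C(\C)CC/C=C(/C)I)[C@H]1[C@H](CO[Si](CC)(CC)CC)OC(=O)[C@@]2(C)O[C@H]2C | intermediate
21 | (1R)-1-[(2S,3S)-2-[(1E,5Z)-6-iodo-2-methylhepta-1,5-dien-1-yl]-4-methylidene-5-oxooxolan-3-yl]-2-oxoethyl (2S,3S)-2,3-dimethyloxirane-2-carboxylate | C=C1C(=O)O[C@@H](/C=C(\C)CC/C=C(/C)I)[C@H]1[C@H](C=O)OC(=O)[C@@]2(C)O[C@H]2C | intermediate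
22 | (3aS,4R,5R,6Z,10E,11aS)-5-hydroxy-6,10-dimethyl-3-methylidene-2-oxo-2,3,3a,4,5,8,9,11a-octahydrocyclodeca[b]furan-4-yl (2S,3S)-2,3-dimethyloxirane-2-carboxylate | C=C1C(=O)O[C@H]2/C=C(\C)CC/C=C(/C)[C@@H](O)[C@H](OC(=O)[C@@]3(C)O[C@H]3C)[C@@H]12 | target

Total step count: 15. Longest linear sequence: 10 steps (steps 1–4, 7–9, 13–15, from geranyl acetate).

Steps most likely to fail

Step 15. The alkenylchromium may add to the wrong face of the C9 aldehyde or with low facial selectivity, and intermolecular coupling may compete with ring closure. The fallback sets out from 21: the ring is closed as before, and the 9-epimer F1, alone or mixed with 22, is oxidised with Dess–Martin periodinane (NaHCO3, CH2Cl2) to the C9 enone F2. F2 is then reduced under reagent control with the (R)-CBS oxazaborolidine and catecholborane at −78 °C (alkenyl side as the large group), which comes back to the route at 22.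

Step 7. The allylindium may add to the enal with poor or reversed facial selectivity relative to the dioxolane centre, so that C6 and C7 are set in the wrong sense while the syn (cis-lactone) relationship still holds. The fallback sets out from 6 and uses the enantiomeric fragment. (R)-Glyceraldehyde acetonide F3 (commercial) is taken through the Baylis–Hillman adduct F4 to the bromide F5 as in steps 5 and 6. Indium allylation of 6 with F5 then gives, through the hydroxy ester F6, the lactone F7 with the correct C6 and C7 centres and the opposite C8 centre. Hydrolysis to the diol F8 and silylation to the silyl ether F9 follow steps 8 and 9. The ester is then installed with inversion at C8 by a Mitsunobu reaction of F9 with acid 18 (PPh3, DIAD, toluene, 0 °C), which comes back to the route at 20.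

Step 14. The amine base may epimerise C8 of the α-acyloxy aldehyde, or the silyl ether may be cleaved incompletely under the Swern activation. The fallback sets out from 20: HF·pyridine with extra pyridine in THF at 0 °C removes the silyl group to give the primary alcohol F10, which is oxidised without amine base (Dess–Martin periodinane, NaHCO3, CH2Cl2, 0 °C), coming back to the route at 21.

Further compounds
F1 | step 15 | 9-epimer of 22, (3aS,4R,5S,6Z,10E,11aS)-5-hydroxy-6,10-dimethyl-3-methylidene-2-oxo-2,3,3a,4,5,8,9,11a-octahydrocyclodeca[b]furan-4-yl (2S,3S)-2,3-dimethyloxirane-2-carboxylate | C=C1C(=O)O[C@H]2/C=C(\C)CC/C=C(/C)[C@H](O)[C@H](OC(=O)[C@@]3(C)O[C@H]3C)[C@@H]12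
F2 | step 15 | C9 enone, (3aS,4R,6Z,10E,11aS)-6,10-dimethyl-3-methylidene-2,5-dioxo-2,3,3a,4,5,8,9,11a-octahydrocyclodeca[b]furan-4-yl (2S,3S)-2,3-dimethyloxirane-2-carboxylate | C=C1C(=O)O[C@H]2/C=C(\C)CC/C=C(/C)C(=O)[C@H](OC(=O)[C@@]3(C)O[C@H]3C)[C@@H]12
F3 | step 7 | (R)-glyceraldehyde acetonide, (4R)-2,2-dimethyl-1,3-dioxolane-4-carbaldehyde | O=C[C@H]1COC(C)(C)O1
F4 | step 7 | methyl 2-{hydroxy[(4R)-2,2-dimethyl-1,3-dioxolan-4-yl]methyl}prop-2-enoate (carbinol epimers) | C=C(C(=O)OC)C(O)[C@H]1COC(C)(C)O1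
F5 | step 7 | methyl (2Z)-2-(bromomethyl)-3-[(4S)-2,2-dimethyl-1,3-dioxolan-4-yl]prop-2-enoate | COC(=O)/C(CBr)=C/[C@H]1COC(C)(C)O1
F6 | step 7 | methyl (3S,4S,5E,9Z)-3-[(4S)-2,2-dimethyl-1,3-dioxolan-4-yl]-4-hydroxy-10-iodo-6-methyl-2-methylideneundeca-5,9-dienoate | C=C(C(=O)OC)[C@@H]([C@@H](O)/C=C(\C)CC/C=C(/C)I)[C@H]1COC(C)(C)O1
F7 | step 7 | (4S,5S)-4-[(4S)-2,2-dimethyl-1,3-dioxolan-4-yl]-5-[(1E,5Z)-6-iodo-2-methylhepta-1,5-dien-1-yl]-3-methylideneoxolan-2-one | C=C1C(=O)O[C@@H](/C=C(\C)CC/C=C(/C)I)[C@H]1[C@H]2COC(C)(C)O2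
F8 | step 7 | (4R,5S)-4-[(1S)-1,2-dihydroxyethyl]-5-[(1E,5Z)-6-iodo-2-methylhepta-1,5-dien-1-yl]-3-methylideneoxolan-2-one | C=C1C(=O)O[C@@H](/C=C(\C)CC/C=C(/C)I)[C@H]1[C@H](O)CO
F9 | step 7 | (4R,5S)-4-[(1S)-1-hydroxy-2-(triethylsilyloxy)ethyl]-5-[(1E,5Z)-6-iodo-2-methylhepta-1,5-dien-1-yl]-3-methylideneoxolan-2-one | C=C1C(=O)O[C@@H](/C=C(\C)CC/C=C(/C)I)[C@H]1[C@H](O)CO[Si](CC)(CC)CC
F10 | step 14 | (1R)-2-hydroxy-1-[(2S,3S)-2-[(1E,5Z)-6-iodo-2-methylhepta-1,5-dien-1-yl]-4-methylidene-5-oxooxolan-3-yl]ethyl (2S,3S)-2,3-dimethyloxirane-2-carboxylate | C=C1C(=O)O[C@@H](/C=C(\C)CC/C=C(/C)I)[C@H]1[C@H](CO)OC(=O)[C@@]2(C)O[C@H]2C
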